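**Retrosynthetic overview**
- Epiphorellic acid 1 comes from a benzyl-protected diaryl ether by O-methylation of the free C4' hydroxyl of ring B, then hydrogenolysis of the ring B benzyl ester and the ring A benzyl ether.
- The strategy rests on ring B: it is an olivetolic acid unit (C1' carboxyl, C2' and C4' oxygens, C6' pentyl) with the ether oxygen on C5'. Its atoms are those of a 3,5,7-trioxododecanoate (C1 = carboxyl carbon, C2 to C7 = C1' to C6') carrying the ring A aryloxy group on chain C6.
- Key disconnection: the C1'–C6' bond (chain C2 to C7) by intramolecular aldol condensation and aromatization of the benzyl triketo ester. Ring B is the only ring formed; ring A is bought intact as methyl olivetolate.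
- The chain is cut at C1–C2 (carboxylation of a triketone trianion with dibenzyl carbonate) and at C3–C4 (acetylation of a diketone dianion). The C6–O bond comes from the ring A phenoxide and 3-chlorononane-2,4-dione.

Key step: step 6

Remark on the chemistry: the aryloxy-bearing carbon between two ketones is a labile stereocentre that vanishes on aromatization, so the di- and triketones are racemic and drawn as keto tautomers; the target has no stereocentre.

**Step 1**
Reactants: 1 methyl olivetolate (methyl 2,4-dihydroxy-6-pentylbenzoate)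
Product: 2 methyl 4-(benzyloxy)-2-hydroxy-6-pentylbenzoate
Conditions: BnBr (1.05 equiv), K2CO3 (1.1 equiv), acetone, reflux
Reagents that add atoms: benzyl bromide, BrCc1ccccc1
Why: Williamson ether synthesis: the C2 hydroxyl is hydrogen-bonded to the ester carbonyl and is the weaker acid and nucleophile, so one equivalent of base and halide should benzylate O-4 only.

**Step 2**
Reactants: 3 nonane-2,4-dione
Product: 4 3-chlorononane-2,4-dione (racemic)
Conditions: SO2Cl2 (1.0 equiv), CH2Cl2, 0 °C to rt
Reagents that add atoms: sulfuryl chloride, O=S(=O)(Cl)Cl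
Why: Electrophilic alpha-chlorination of a beta-diketone through its enol: C3 is the only doubly activated carbon, and one equivalent of sulfuryl chloride should stop at the monochloride.

**Step 3**
Reactants: 2 methyl 4-(benzyloxy)-2-hydroxy-6-pentylbenzoate; 4 3-chlorononane-2,4-dione (1.3 equiv)
Product: 5 methyl 4-(benzyloxy)-2-[(2,4-dioxononan-3-yl)oxy]-6-pentylbenzoate (racemic)
Conditions: Cs2CO3 (1.2 equiv), acetone, 55 °C
Reagents that add atoms: none
Why: Williamson-type SN2 displacement of the chloride of an alpha-chloro-beta-diketone by a cesium phenoxide, a known way to 3-aryloxy-1,3-diketones: the only free phenol of 2 is the nucleophile, and the methyl ester, flanked by two ortho substituents, should not be attacked by the weakly nucleophilic diketonate that forms.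

**Step 4**
Reactants: 5 methyl 4-(benzyloxy)-2-[(2,4-dioxononan-3-yl)oxy]-6-pentylbenzoate; 6 N-methoxy-N-methylacetamide (1.1 equiv)
Product: 9 methyl 4-(benzyloxy)-2-[(2,4,6-trioxoundecan-5-yl)oxy]-6-pentylbenzoate, via dilithium dienediolate 7 (not isolated), via dilithium hemiaminal adduct 8 (not isolated)
Conditions: LiN(i-Pr)2 (2.05 equiv), THF, -78 to 0 °C; then 6, -78 to -20 °C; cold 1 M HCl
Reagents that add atoms: none
Why: Claisen-type acylation of a beta-diketone dianion at its terminal carbon by an N-methoxy-N-methyl amide: the second deprotonation should take the unhindered methyl and not the hexanoyl methylene, the terminal carbon of 7 is by far its most nucleophilic site, and chelated adduct 8 releases the new ketone only on work-up, so no product proton quenches unreacted dianion.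

**Step 5**
Reactants: 9 methyl 4-(benzyloxy)-2-[(2,4,6-trioxoundecan-5-yl)oxy]-6-pentylbenzoate; 10 dibenzyl carbonate (1.2 equiv)
Product: 12 benzyl 6-[5-(benzyloxy)-2-(methoxycarbonyl)-3-pentylphenoxy]-3,5,7-trioxododecanoate, via trilithium trienolate 11 (not isolated)
Conditions: LiN(i-Pr)2 (3.0 equiv), THF, -78 to 0 °C; LiN(SiMe3)2 (1.1 equiv), then 10, -78 to -10 °C; cold 1 M HCl; used without chromatography
Reagents that add atoms: none
Why: Claisen-type C-carboxylation of a beta-triketone trianion by a dialkyl carbonate: after the two doubly activated positions the third equivalent of amide base removes a methyl proton, the terminal carbon of 11 attacks the carbonate, and LiN(SiMe3)2 takes up the acidic C2–H of the product while being too weak to metalate the benzylic CH2 of ring A.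

**Step 6**
Reactants: 12 benzyl 6-[5-(benzyloxy)-2-(methoxycarbonyl)-3-pentylphenoxy]-3,5,7-trioxododecanoate
Product: 14 benzyl 3-[5-(benzyloxy)-2-(methoxycarbonyl)-3-pentylphenoxy]-4,6-dihydroxy-2-pentylbenzoate, via cyclic aldol adduct 13 (not isolated)
Conditions: Cs2CO3 (3 equiv), THF/i-PrOH (10:1), 0 °C to rt; then HCl (4 M in dioxane), rt
Reagents that add atoms: none
Why: Cs2CO3 converts 12 into its polyenolate, in which C2 (the methylene between the benzyl ester and the C3 ketone) adds to the C7 ketone to give cyclohexanedione aldol 13 with the new C2–C7 bond, the C1'–C6' bond of ring B. HCl then eliminates the tertiary hydroxyl and the C3 and C5 carbonyls enolize, so the ring aromatizes with C1 as the ester carbon, C3 and C5 as the hydroxyl-bearing C2' and C4', C6 as the aryloxy-bearing C5' and C7 as the pentyl-bearing C6'. The closest known reaction is the base-mediated aldol cyclization and dehydrative aromatization of 3,5,7-triketo esters to 6-alkylresorcylates, the laboratory counterpart of the polyketide folding that gives olivetolic acid. Ring B closes by a 6-(enolexo)-exo-trig intramolecular aldol addition; the stereocentres of 13 are all erased on aromatization, so none needs control. The selectivity needed is C2-to-C7 aldol over C6-to-C1 Claisen closure, C8-to-C3 aldol, lactonization to a pyranone and attack of C6 on the ring A ester: C2 is the only doubly activated carbon that can reach a ketone through a six-membered ring, C8 is only singly activated, and because C6 carries the aryloxy group any acylation at C6 gives a quaternary, non-aromatizable product and stays reversible. The ring A methyl ester is shielded by its two ortho substituents, and a carbonate base in a weakly protic medium should keep ester exchange and retro-Claisen cleavage slow.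

**Step 7**
Reactants: 14 benzyl 3-[5-(benzyloxy)-2-(methoxycarbonyl)-3-pentylphenoxy]-4,6-dihydroxy-2-pentylbenzoate
Product: 15 benzyl 3-[5-(benzyloxy)-2-(methoxycarbonyl)-3-pentylphenoxy]-6-hydroxy-4-methoxy-2-pentylbenzoate
Conditions: MeI (1.2 equiv), K2CO3 (1.2 equiv), acetone, rt to 40 °C
Reagents that add atoms: iodomethane, CI
Why: Williamson O-methylation under mild carbonate conditions: the hydroxyl ortho to the benzyl ester (C2' of ring B) is chelated to the ester carbonyl, so the free hydroxyl para to the ester (C4') should be the only phenol that reacts, the ring A phenol being masked as its benzyl ether.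

**Step 8**
Reactants: 15 benzyl 3-[5-(benzyloxy)-2-(methoxycarbonyl)-3-pentylphenoxy]-6-hydroxy-4-methoxy-2-pentylbenzoate
Product: 16 epiphorellic acid 1
Conditions: H2 (1 atm), 10% Pd/C, EtOAc, rt
Reagents that add atoms: none
Why: Catalytic hydrogenolysis of benzylic C–O bonds: the benzyl ester and the benzyl ether should both be cleaved to the free acid and phenol, while the diaryl ether, the methyl ester and the aryl methyl ether are inert at rt and one atmosphere.

**Compound list**
1 | methyl olivetolate (methyl 2,4-dihydroxy-6-pentylbenzoate) | CCCCCc1cc(O)cc(O)c1C(=O)OC | starting material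
2 | methyl 4-(benzyloxy)-2-hydroxy-6-pentylbenzoate | CCCCCc1cc(OCc2ccccc2)cc(O)c1C(=O)OC | intermediate
3 | nonane-2,4-dione | CCCCCC(=O)CC(C)=O | starting material
4 | 3-chlorononane-2,4-dione (racemic) | CCCCCC(=O)C(Cl)C(C)=O | intermediate
5 | methyl 4-(benzyloxy)-2-[(2,4-dioxononan-3-yl)oxy]-6-pentylbenzoate (racemic) | CCCCCC(=O)C(Oc1cc(OCc2ccccc2)cc(CCCCC)c1C(=O)OC)C(C)=O | intermediate
6 | N-methoxy-N-methylacetamide | CC(=O)N(C)OC | starting material
7 | dilithium dienediolate of 5 (deprotonated at C3 and at the methyl carbon) | [Li+].[Li+].C=C([O-])C(Oc1cc(OCc2ccccc2)cc(CCCCC)c1C(=O)OC)=C([O-])CCCCC | intermediate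
8 | dilithium hemiaminal adduct of 7 with 6 (enolate alkoxide, tetrahedral N-methoxy-N-methyl hemiaminal carbon) | [Li+].[Li+].CCCCCC([O-])=C(Oc1cc(OCc2ccccc2)cc(CCCCC)c1C(=O)OC)C(=O)CC(C)([O-])N(C)OC | intermediate
9 | methyl 4-(benzyloxy)-2-[(2,4,6-trioxoundecan-5-yl)oxy]-6-pentylbenzoate (racemic) | CCCCCC(=O)C(Oc1cc(OCc2ccccc2)cc(CCCCC)c1C(=O)OC)C(=O)CC(C)=O | intermediate
10 | dibenzyl carbonate | O=C(OCc1ccccc1)OCc1ccccc1 | starting material
11 | trilithium trienolate of 9 (deprotonated at C3, C5 and the methyl carbon) | [Li+].[Li+].[Li+].C=C([O-])C=C([O-])C(Oc1cc(OCc2ccccc2)cc(CCCCC)c1C(=O)OC)=C([O-])CCCCC | intermediate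
12 | benzyl 6-[5-(benzyloxy)-2-(methoxycarbonyl)-3-pentylphenoxy]-3,5,7-trioxododecanoate (racemic, triketo tautomer) | CCCCCC(=O)C(Oc1cc(OCc2ccccc2)cc(CCCCC)c1C(=O)OC)C(=O)CC(=O)CC(=O)OCc1ccccc1 | intermediate
13 | benzyl 3-[5-(benzyloxy)-2-(methoxycarbonyl)-3-pentylphenoxy]-2-hydroxy-4,6-dioxo-2-pentylcyclohexane-1-carboxylate (mixture of diastereomers and tautomers) | CCCCCC1(O)C(Oc2cc(OCc3ccccc3)cc(CCCCC)c2C(=O)OC)C(=O)CC(=O)C1C(=O)OCc1ccccc1 | intermediate
14 | benzyl 3-[5-(benzyloxy)-2-(methoxycarbonyl)-3-pentylphenoxy]-4,6-dihydroxy-2-pentylbenzoate | CCCCCc1cc(OCc2ccccc2)cc(Oc2c(O)cc(O)c(C(=O)OCc3ccccc3)c2CCCCC)c1C(=O)OC | intermediate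
15 | benzyl 3-[5-(benzyloxy)-2-(methoxycarbonyl)-3-pentylphenoxy]-6-hydroxy-4-methoxy-2-pentylbenzoate | CCCCCc1cc(OCc2ccccc2)cc(Oc2c(OC)cc(O)c(C(=O)OCc3ccccc3)c2CCCCC)c1C(=O)OC | intermediate
16 | epiphorellic acid 1 | CCCCCc1cc(O)cc(Oc2c(OC)cc(O)c(C(=O)O)c2CCCCC)c1C(=O)OC | target

**Step count**
Total steps: 8. Longest linear sequence: 7 steps (1 or 3 to 16).

**Steps most likely to fail**

Step 6 (key step). The polyenolate may close through oxygen instead of carbon (C5 enolate oxygen onto the C1 ester, loss of benzyl alcohol, pyranone formation). The C6 carbanion may also acylate itself on the ring A ester and then lose an acyl group by retro-Claisen cleavage, or dehydration of the aldol may stall. The fallback brings ring B in preformed and makes the ether C–O bond by Ullmann coupling; it sets out from 1 and 2 and comes back to the route at 16. Compound 1 would be methylated at O-4 (MeI, K2CO3, acetone) to methyl 2-hydroxy-4-methoxy-6-pentylbenzoate F1. Iodination para to the free hydroxyl (N-iodosuccinimide, MeCN) should give methyl 6-hydroxy-3-iodo-4-methoxy-2-pentylbenzoate F2. Saponification (KOH, aqueous DMSO, 80 °C) would give 6-hydroxy-3-iodo-4-methoxy-2-pentylbenzoic acid F3, and double benzylation (BnBr, Cs2CO3, DMF) benzyl 6-(benzyloxy)-3-iodo-4-methoxy-2-pentylbenzoate F4. Ullmann diaryl ether coupling of F4 with phenol 2 (CuI, N,N-dimethylglycine, Cs2CO3, dioxane, 100 °C) should give benzyl 6-(benzyloxy)-3-[5-(benzyloxy)-2-(methoxycarbonyl)-3-pentylphenoxy]-4-methoxy-2-pentylbenzoate F5. Hydrogenolysis under the conditions of step 8 then gives 16.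

Step 5. The third deprotonation may occur at the hexanoyl methylene or at the benzylic CH2 of ring A, proton transfer from the product may stop the conversion, and 12 may cyclize in an uncontrolled way on work-up. The fallback avoids the trianion by soft enolization and decarboxylation; it sets out from 5 and comes back at 12. The dianion of 5, formed as in step 4, would be carboxylated with diallyl carbonate to allyl 4-[5-(benzyloxy)-2-(methoxycarbonyl)-3-pentylphenoxy]-3,5-dioxodecanoate F6. Magnesium-chelate C-acylation at the carbon between the allyl ester and the ketone (MgCl2, pyridine, benzyl 3-chloro-3-oxopropanoate, CH2Cl2, 0 °C) should give 1-allyl 5-benzyl 2-{2-[5-(benzyloxy)-2-(methoxycarbonyl)-3-pentylphenoxy]-3-oxooctanoyl}-3-oxopentanedioate F7. Pd(PPh3)4 (cat.) with morpholine in THF would remove the allyl group, the resulting diacylacetic acid loses CO2, and 12 results.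

Step 3. The chlorodiketone is held as its unreactive cesium enolate while the phenoxide is hindered and chelated, so substitution may be slow and be overtaken by retro-Claisen deacylation of the diketone. The fallback forms the C–O bond under neutral conditions by carbenoid O–H insertion; it sets out from 3 and 2 and comes back at 5. Regitz diazo transfer to 3 (p-acetamidobenzenesulfonyl azide, Et3N, MeCN) would give 3-diazononane-2,4-dione F8. Its decomposition with Rh2(OAc)4 (1 mol%) in toluene at 60 °C in the presence of phenol 2 should give 5 by insertion of the carbenoid into the phenolic O–H bond.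

**Further compounds**
F1 | step 6 | methyl 2-hydroxy-4-methoxy-6-pentylbenzoate | CCCCCc1cc(OC)cc(O)c1C(=O)OC
F2 | step 6 | methyl 6-hydroxy-3-iodo-4-methoxy-2-pentylbenzoate | CCCCCc1c(I)c(OC)cc(O)c1C(=O)OC
F3 | step 6 | 6-hydroxy-3-iodo-4-methoxy-2-pentylbenzoic acid | CCCCCc1c(I)c(OC)cc(O)c1C(=O)O
F4 | step 6 | benzyl 6-(benzyloxy)-3-iodo-4-methoxy-2-pentylbenzoate | CCCCCc1c(I)c(OC)cc(OCc2ccccc2)c1C(=O)OCc1ccccc1
F5 | step 6 | benzyl 6-(benzyloxy)-3-[5-(benzyloxy)-2-(methoxycarbonyl)-3-pentylphenoxy]-4-methoxy-2-pentylbenzoate | CCCCCc1cc(OCc2ccccc2)cc(Oc2c(OC)cc(OCc3ccccc3)c(C(=O)OCc3ccccc3)c2CCCCC)c1C(=O)OC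
F6 | step 5 | allyl 4-[5-(benzyloxy)-2-(methoxycarbonyl)-3-pentylphenoxy]-3,5-dioxodecanoate | C=CCOC(=O)CC(=O)C(Oc1cc(OCc2ccccc2)cc(CCCCC)c1C(=O)OC)C(=O)CCCCC
F7 | step 5 | 1-allyl 5-benzyl 2-{2-[5-(benzyloxy)-2-(methoxycarbonyl)-3-pentylphenoxy]-3-oxooctanoyl}-3-oxopentanedioate | C=CCOC(=O)C(C(=O)CC(=O)OCc1ccccc1)C(=O)C(Oc1cc(OCc2ccccc2)cc(CCCCC)c1C(=O)OC)C(=O)CCCCC
F8 | step 3 | 3-diazononane-2,4-dione | CCCCCC(=O)C(=[N+]=[N-])C(C)=O
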